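(The runs come from a simulation with made-up constants, and the scatter is random.)

Take logarithms before you back your hunch that the warmest flask wins; I did, and I did not back it. Here is what stood before me:

| setting | Tuesday's | Sunday's | Thursday's | south-east | north | north-east | north-west |
|---|---|---|---|---|---|---|---|
| G | 0.014 M | 0.022 M | 0.010 M | 0.010 M | 0.010 M | 0.010 M | 0.010 M |
| D | 0.030 M | 0.030 M | 0.045 M | 0.0300 M | 0.0300 M | 0.0300 M | 0.0300 M |
| L | 50 µM | 50 µM | 50 µM | 50 µM | 50 µM | 50 µM | 50 µM |
| temperature | −11 °C | 30 °C | −11 °C | 20 °C | −30 °C | −5 °C | 45 °C |
| remark | run made earlier | run made earlier | run made earlier |  |  |  |  |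
| time |  |  |  | 3.0 min | 3.0 min | 3.0 min | 3.0 min |

Tuesday's run (percent of the G charged)

| time / min | E / % |
|---|---|
| 0.833 | 65.0 |
| 1.33 | 80.7 |
| 2.50 | 93.3 |
| 5.00 | 94.7 |
| 10.0 | 90.1 |

Sunday's run (percent of the G charged)

| time / s | E / % |
|---|---|
| 10.0 | 67.4 |
| 15.0 | 76.7 |
| 30.0 | 84.1 |
| 50.0 | 83.8 |
| 80.0 | 80.0 |

Thursday's run (percent of the G charged)

| time / min | E / % |
|---|---|
| 1.50 | 84.7 |
| 3.00 | 93.1 |
| 5.00 | 89.8 |
| 6.00 | 87.8 |
| 10.0 | 79.4 |

(each reading ± 0.5 percentage points)

* the best flask by amount of E, in percent of the G charged; "all alike" if 1.5 percentage points covers them all (south-east / north / north-east / north-west / all alike)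
* amount of E at the end, in percent of the G charged, south-east
* amount of E at the end, in percent of the G charged, north
* amount of E at the end, in percent of the G charged, north-east
* amount of E at the end, in percent of the G charged, north-west

- what may be going on: G + L <-> L + X; D + L + X -> L + E; D + E -> Z

In these runs the readings of E rose to a peak and then fell, which I put down to the step D + E → Z (overreaction, in the usual word), so I read its rate constant k from the late fall. D was not read, so I reckoned it as its charge less one D per E and two per Z. In Thursday's run, between 5.00 min and 10.0 min, D stood near 0.0335 M, and the readings gave k = 0.736 /M/min at −11 °C. In Sunday's run, between 50.0 s and 80.0 s, D stood near 0.00402 M, and the readings gave 23.1 /M/min at 30 °C, a rough reading. From these I took S, the decade step, meaning the warming that multiplies k by one power of ten: S = 27.4 K.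

Each E lost takes one D, so once G has turned, D minus E holds at a, the charge of D less two D per G charged, in the asked flasks 0.0100 M. The logarithm of D/E, counted in powers of ten, then climbs in a straight line at k·a/2.3 per minute, and E follows from D = E + a. I ran the clock from the start, as if G had turned at once, with D/E at 2.00. North-east, with k = 1.22 /M/min, came to 93.1%. South-east, with 9.97 /M/min, came to 58.9%. North-west, with 81.5 /M/min, climbed 1.06 powers of ten and came to 4.53%. S says nothing of how far G has got. Tuesday's run read 93.3% after 2.50 min, and north was colder than that run, so I put north below north-east without a figure.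

The forecast named north-east as best, with 64% for south-east, 74% for north, 94% for north-east and 14% for north-west, this last called “most uncertain”, and both warm figures stood above mine.

The flasks gave north-east as best, with 93.2% there, 52.2% in south-east, 69.3% in north and 3.55% in north-west.

    G + L ⇌ L + X (K = 1.30, k = 2700 /M/s, Ea = 35.0 kJ/mol, ΔH = −10.0 kJ/mol)
    D + L + X → L + E (k = 4.40 × 10⁵ /M²/s, Ea = 17.0 kJ/mol)
    D + E → Z (k = 0.220 /M/s, Ea = 60.0 kJ/mol)
    (constants at 20 °C)

North-west fell short because of D + E → Z: the same run without that step held 100% of E instead of 3.55%. S puts k in north-east 1.83 powers of ten below north-west, and the same straight climb, run to 12 min, gives 76.1% of E in north-east. The reading of north-east at that time was 75.0%.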